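**Plan**

- Ring numbering: C1 is the quaternary carbinol carrying C7H2OBz, then C2 (OBz), C3=C4, C5 (OBz), C6 (OH). The retrosynthesis cuts, in order, the C5–OBz bond (anti opening of a C5–C6 oxirane), the two C–O bonds of that oxirane, the O2–benzoyl bond, and the C2–O and C3–O bonds of a C2–C3 oxirane whose C3–O bond is spent in a Wharton transposition. This leads back to an achiral para-quinol and 4-hydroxybenzyl alcohol.
- Enabling feature: C1 with O1 and C7 is the sp3 carbon of a para-quinol whose carbonyl sits at C4. C2=C3 and C5=C6 are then enantiotopic enone alkenes, both allylic to O1, and the C2 oxygen beside C3=C4 is what a Wharton reaction leaves from the C2–C3 epoxy ketone.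
- Forward order: the carbocycle is bought as the arene. The sequence is C7–O esterification, dearomatisation to the quinol, first oxirane (C2–C3, key step), Wharton opening to the cis-diol diene, O2 benzoate, second oxirane (C5–C6), benzoate opening at C5.
- Stereochemistry: C1 and C2 come from the tartrate-controlled choice of one enone alkene with oxygen delivery by O1 (oxirane cis to O1). C6 comes from O1-directed epoxidation of C5=C6, and C5 from inversion in the anti opening.

Key step: step 3

Remark: names keep the ring numbering of the target (C1–C6, exocyclic C7), so locants stay fixed along the route; descriptors are the CIP descriptors at those locants.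
Assumption: the sense of induction in step 3 is taken from the Sharpless face rule, which has not been tested on this substrate class; should the quinol respond in the opposite sense, D-(−)-DIPT replaces L-(+)-DIPT and nothing else changes.

**Step 1**
Reactants: 1 4-hydroxybenzyl alcohol; 2 benzoic acid
Product: 3 4-hydroxybenzyl benzoate
Conditions: PPh3, DIAD, THF, 0 °C → rt
Reagents that add atoms: none
Why: Chemoselective Mitsunobu esterification: benzoic acid (pKa about 4) is deprotonated by the betaine far ahead of the phenol, so benzoate displaces the activated primary benzylic oxygen and the phenolic hydroxyl stays free; no stereocentre is formed.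

**Step 2**
Reactants: 3 4-hydroxybenzyl benzoate
Product: 4 (1-hydroxy-4-oxocyclohexa-2,5-dien-1-yl)methyl benzoate
Conditions: PhI(OAc)2 (1.1 equiv), MeCN–H2O (4:1), 0 °C
Reagents that add atoms: water, O
Why: Iodine(III) oxidative dearomatisation of a para-substituted phenol: aryloxy-iodane formation, loss of iodobenzene and capture of the para carbon by water (directly, or through the neighbouring benzoate, whose dioxolanylium ion hydrolyses to the same primary ester) should give the achiral para-quinol, whose mirror plane runs through C1 and C4.

**Step 3**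
Reactants: 4 (1-hydroxy-4-oxocyclohexa-2,5-dien-1-yl)methyl benzoate
Product: 5 [(1R,2R,3S)-2,3-epoxy-1-hydroxy-4-oxocyclohex-5-en-1-yl]methyl benzoate (oxirane cis to the 1-hydroxyl)
Conditions: Ti(OiPr)4 (1.0 equiv), L-(+)-DIPT (1.2 equiv), t-BuOOH (1.2 equiv, anhydrous), 4 Å MS, CH2Cl2, −20 °C; aqueous tartaric acid work-up
Reagents that add atoms: tert-butyl hydroperoxide, CC(C)(C)OO
Why: Proposed new method: the tertiary alkoxide O1 of 4 and a tert-butyl peroxide ligand are expected to sit on the same titanium of the tartrate complex, so that the activated peroxide oxygen is handed to C2, the β-carbon of one enone, and the enolate carbon C3 then closes on the same oxygen with loss of tert-butoxide, a 3-exo-tet closure of the oxirane (C2–O, then C3–O) on the face of O1. The closest known reactions are the Katsuki–Sharpless desymmetrisation of divinyl carbinols, the ligand-free hydroxyl-directed Ti(IV)/TBHP or V(V)/TBHP syn-epoxidation of para-quinols and the tartrate-mediated nucleophilic epoxidation of quinone monoketals, none of which has been shown as an enantioselective epoxidation of a para-quinol. C2 and C3 are set relative to C1 by the intramolecular, suprafacial delivery (oxirane cis to O1), and C1 becomes stereogenic through the choice between the enantiotopic C2=C3 and C5=C6 bonds, which only the tartrate can make. Reading the Sharpless face rule for each alkene with C1 as the carbinol carbon, L-(+)-DIPT places the bound hydroxyl on the delivering face only for the alkene that leads to (1R,2R,3S)-5. The step therefore needs enantiotopic-group selectivity and a stop after one oxygen transfer: the planar dienone holds O1 at the same dihedral angle to both alkenes, so no substrate bias competes with the ligand, and any 5 of the wrong hand still carries its matched alkene and should be drained to the achiral syn,syn-bis-epoxide, raising the enantiomeric purity of 5 as conversion rises.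

**Step 4**
Reactants: 5 [(1R,2R,3S)-2,3-epoxy-1-hydroxy-4-oxocyclohex-5-en-1-yl]methyl benzoate
Product: 7 [(1R,2R)-1,2-dihydroxycyclohexa-3,5-dien-1-yl]methyl benzoate, via epoxy hydrazone 6 (not isolated)
Conditions: N2H4·H2O (2.5 equiv), AcOH (0.2 equiv), MeOH, 0 °C → rt; neutral work-up, used at once
Reagents that add atoms: none
Why: Wharton transposition: hydrazone 6 forms at C4, the alkenyl diazene produced by opening of the oxirane at C3 loses nitrogen, and the C2–O bond is never broken, so the C2 hydroxyl stays cis to O1 while C3=C4 appears beside the surviving C5=C6; the neopentyl β-carbon C6 should resist conjugate addition and the short, cold exposure should spare the benzoate.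

**Step 5**
Reactants: 7 [(1R,2R)-1,2-dihydroxycyclohexa-3,5-dien-1-yl]methyl benzoate
Product: 8 [(1R,2R)-2-(benzoyloxy)-1-hydroxycyclohexa-3,5-dien-1-yl]methyl benzoate
Conditions: BzCl (1.1 equiv), pyridine, CH2Cl2, −20 → 0 °C
Reagents that add atoms: benzoyl chloride, O=C(Cl)c1ccccc1
Why: Pyridine-mediated acylation distinguishes the secondary allylic hydroxyl from the tertiary one on steric grounds, so only O2 is benzoylated and no stereocentre is touched.

**Step 6**
Reactants: 8 [(1R,2R)-2-(benzoyloxy)-1-hydroxycyclohexa-3,5-dien-1-yl]methyl benzoate
Product: 9 [(1R,2R,5S,6S)-2-(benzoyloxy)-5,6-epoxy-1-hydroxycyclohex-3-en-1-yl]methyl benzoate (oxirane cis to the 1-hydroxyl)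
Conditions: VO(acac)2 (5 mol %), t-BuOOH (1.2 equiv), CH2Cl2, 0 °C
Reagents that add atoms: tert-butyl hydroperoxide, CC(C)(C)OO
Why: Vanadium-catalysed hydroxyl-directed epoxidation of an allylic alcohol: O1, the only free hydroxyl, binds vanadium and delivers the peroxide oxygen to its own allylic alkene C5=C6 on its own face, setting C5 and C6 with the oxirane cis to O1, while C3=C4 is only homoallylic to O1 and deactivated by the allylic benzoate.

**Step 7**
Reactants: 9 [(1R,2R,5S,6S)-2-(benzoyloxy)-5,6-epoxy-1-hydroxycyclohex-3-en-1-yl]methyl benzoate; 2 benzoic acid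
Product: 10 [(1S,2R,5R,6S)-2,5-bis(benzoyloxy)-1,6-dihydroxycyclohex-3-en-1-yl]methyl benzoate
Conditions: PhCO2H (2 equiv), Ti(OiPr)4 (1.5 equiv), CH2Cl2, rt; aqueous tartaric acid work-up
Reagents that add atoms: none
Why: Titanium-mediated C-3 opening of a 2,3-epoxy alcohol by a carboxylic acid: titanium bridges O1 and the oxirane oxygen, and benzoate attacks the distal carbon C5, which is also the allylic one, with inversion, giving the 5-benzoate trans to the 6-hydroxyl; C6 is shielded by the quaternary C1.

**Compound list**

1 | 4-hydroxybenzyl alcohol | OCc1ccc(O)cc1 | starting material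
2 | benzoic acid | OC(=O)c1ccccc1 | starting material
3 | 4-hydroxybenzyl benzoate | O=C(OCc1ccc(O)cc1)c1ccccc1 | intermediate
4 | (1-hydroxy-4-oxocyclohexa-2,5-dien-1-yl)methyl benzoate (achiral para-quinol) | O=C1C=CC(O)(COC(=O)c2ccccc2)C=C1 | intermediate
5 | [(1R,2R,3S)-2,3-epoxy-1-hydroxy-4-oxocyclohex-5-en-1-yl]methyl benzoate | O=C(OC[C@@]1(O)[C@@H]2O[C@@H]2C(=O)C=C1)c1ccccc1 | intermediate
6 | [(1R,2R,3R)-2,3-epoxy-4-hydrazinylidene-1-hydroxycyclohex-5-en-1-yl]methyl benzoate (hydrazone of 5, formed in the flask, C=N geometry open) | O=C(OC[C@@]1(O)[C@@H]2O[C@@H]2C(=NN)C=C1)c1ccccc1 | intermediate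
7 | [(1R,2R)-1,2-dihydroxycyclohexa-3,5-dien-1-yl]methyl benzoate (cis-diol) | O=C(OC[C@@]1(O)[C@H](O)C=CC=C1)c1ccccc1 | intermediate
8 | [(1R,2R)-2-(benzoyloxy)-1-hydroxycyclohexa-3,5-dien-1-yl]methyl benzoate | O=C(OC[C@@]1(O)[C@H](OC(=O)c2ccccc2)C=CC=C1)c1ccccc1 | intermediate
9 | [(1R,2R,5S,6S)-2-(benzoyloxy)-5,6-epoxy-1-hydroxycyclohex-3-en-1-yl]methyl benzoate | O=C(OC[C@@]1(O)[C@H](OC(=O)c2ccccc2)C=C[C@@H]2O[C@H]12)c1ccccc1 | intermediate
10 | [(1S,2R,5R,6S)-2,5-bis(benzoyloxy)-1,6-dihydroxycyclohex-3-en-1-yl]methyl benzoate | O=C(OC[C@@]1(O)[C@H](OC(=O)c2ccccc2)C=C[C@@H](OC(=O)c2ccccc2)[C@@H]1O)c1ccccc1 | target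

Total step count: 7
Longest linear sequence: 7 steps (1 → 3 → 4 → 5 → 7 → 8 → 9 → 10)

**Steps most likely to fail**

Risk 1, step 3 (proposed new method). The process at risk is the discrimination between the two enantiotopic enone alkenes, which may be weak or of the opposite sense. Oxygen transfer from a hindered tertiary titanium alkoxide to an electron-poor alkene may also be too slow to compete with ligand-free background epoxidation. The fallback takes its chirality from a known enzymatic arene dihydroxylation and sets out from benzoic acid 2. Whole-cell oxidation with the dehydrogenase-deficient strain Ralstonia eutropha B9 should give (1S,2R)-1,2-dihydroxycyclohexa-3,5-diene-1-carboxylic acid F1, which has the C1/C2 configuration of 7. Trimethylsilyldiazomethane in methanol–toluene should convert it into methyl (1S,2R)-1,2-dihydroxycyclohexa-3,5-diene-1-carboxylate F2. Lithium aluminium hydride in THF at 0 °C should reduce the ester to (1R,2R)-1-(hydroxymethyl)cyclohexa-3,5-diene-1,2-diol F3. Benzoyl chloride (2.2 equiv) in pyridine at 0 °C should then acylate the primary and the secondary hydroxyl and leave the tertiary one, which brings the material back to the route at compound 8, ahead of step 6.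

Risk 2, step 4. The processes at risk are hydrazinolysis of the primary benzoate, poor turnover of the dienyl diazene, and acid-promoted dehydration of the cis-diol diene to a phenol. The fallback avoids hydrazine and sets out from compound 5. Luche reduction (NaBH4, CeCl3·7H2O, MeOH, −78 °C) should give [(1R,2R,3R,4R)-2,3-epoxy-1,4-dihydroxycyclohex-5-en-1-yl]methyl benzoate F4, with hydride expected anti to the oxirane (either C4 epimer would serve). Methanesulfonyl chloride and triethylamine at −20 °C should sulfonylate only the secondary allylic hydroxyl to give [(1R,2R,3S,4R)-2,3-epoxy-1-hydroxy-4-(methylsulfonyloxy)cyclohex-5-en-1-yl]methyl benzoate F5. Without storage, sodium iodide and zinc dust in acetone at room temperature should exchange the sulfonate for iodide and reductively open the oxirane from C3 (reductive elimination of a 2,3-epoxy halide). This returns the material to the route at compound 7.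

Risk 3, step 7. The processes at risk are acyl transfer between the benzoates and titanium isopropoxide, incorporation of isopropoxide, and opening with allylic shift at C3. The fallback separates opening from acylation and sets out from compound 9. Mild acid-catalysed hydrolysis (0.05 M HClO4 in THF–H2O, 0 °C) should open the oxirane at the allylic carbon with inversion to give [(1S,2R,5R,6S)-2-(benzoyloxy)-1,5,6-trihydroxycyclohex-3-en-1-yl]methyl benzoate F6. Benzoyl chloride (1.05 equiv) with 2,4,6-collidine in CH2Cl2 at −40 °C should then acylate the allylic 5-hydroxyl in preference to the 6-hydroxyl, which is flanked by the quaternary centre, and to the tertiary 1-hydroxyl. This arrives at compound 10.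

**Further compounds**

F1 | step 3 | (1S,2R)-1,2-dihydroxycyclohexa-3,5-diene-1-carboxylic acid | OC(=O)[C@@]1(O)[C@H](O)C=CC=C1
F2 | step 3 | methyl (1S,2R)-1,2-dihydroxycyclohexa-3,5-diene-1-carboxylate | COC(=O)[C@@]1(O)[C@H](O)C=CC=C1
F3 | step 3 | (1R,2R)-1-(hydroxymethyl)cyclohexa-3,5-diene-1,2-diol | OC[C@@]1(O)[C@H](O)C=CC=C1
F4 | step 4 | [(1R,2R,3R,4R)-2,3-epoxy-1,4-dihydroxycyclohex-5-en-1-yl]methyl benzoate | O=C(OC[C@@]1(O)[C@@H]2O[C@@H]2[C@H](O)C=C1)c1ccccc1
F5 | step 4 | [(1R,2R,3S,4R)-2,3-epoxy-1-hydroxy-4-(methylsulfonyloxy)cyclohex-5-en-1-yl]methyl benzoate | O=C(OC[C@@]1(O)[C@@H]2O[C@@H]2[C@H](OS(C)(=O)=O)C=C1)c1ccccc1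
F6 | step 7 | [(1S,2R,5R,6S)-2-(benzoyloxy)-1,5,6-trihydroxycyclohex-3-en-1-yl]methyl benzoate | O=C(OC[C@@]1(O)[C@H](OC(=O)c2ccccc2)C=C[C@@H](O)[C@@H]1O)c1ccccc1
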